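**Retrosynthetic overview**
1. Feature (lignan numbering): two cis-fused oxolanes, ring A (C7'–O–C9–C8–C8') and ring B (C8–C7–O–C9'–C8'). The carbinol carbon C8 and its neighbour C8' can serve as the two carbons of a C8-oxygenated enol ether inside ring A, and C7 and C9' of ring B are joined only through one oxygen.
2. Ring B therefore comes from a γ-lactone (C9' as C=O), itself from Baeyer–Villiger oxygen insertion into the C7–C9' bond of a cyclobutanone C8–C7–C9'(=O)–C8' fused to ring A; the lactone carbonyl is then taken to CH2 by reduction and reclosure.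
3. The cyclobutanone comes from a [2+2] cycloaddition of (4-silyloxy-3-methoxyphenyl)ketene (from homovanillic acid) across the C8=C8' silyl enol ether of (S)-5-aryl-3-silyloxy-2,5-dihydrofuran, forming C7–C8 and C9'–C8'.
4. The dihydrofuran comes from kinetic enol silylation of (S)-5-aryl-oxolan-3-one, made by gold-catalysed oxidative cyclisation of the (S)-homopropargylic alcohol from asymmetric propargylation of O-silyl vanillin.
5. Ring order: ring A, then the temporary four-membered ring, then ring B.

Key step: step 7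

Notation: Ar = 4-(tert-butyldimethylsilyloxy)-3-methoxyphenyl; TBS = tert-butyldimethylsilyl; atoms carry the lignan labels C7, C8, C9, C7', C8', C9'.

Assumption: in step 2 the (S)-phosphoric acid is taken to give the (S)-carbinol, as the (R)-acid gives (R)-carbinols from aryl aldehydes in this reaction type; were the sense reversed for aldehyde 2, the (R)-acid would be used and nothing else changes.

**Step 1**
Reactants: 1 vanillin
Product: 2 4-(tert-butyldimethylsilyloxy)-3-methoxybenzaldehyde
Conditions: TBSCl (1.2 equiv), imidazole (2 equiv), DMF, rt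
Reagents that add atoms: tert-butyldimethylsilyl chloride, CC(C)(C)[Si](C)(C)Cl
Why: Imidazole-promoted O-silylation of a phenol; the silyl ether masks the phenol through the later base, peracid and hydride steps and is removed by fluoride, avoiding a hydrogenolysis that would endanger the benzylic ethers of the target.

**Step 2**
Reactants: 2 4-(tert-butyldimethylsilyloxy)-3-methoxybenzaldehyde; 3 allenylboronic acid pinacol ester
Product: 5 (S)-1-Ar-but-3-yn-1-ol, via O-boryl ether 4 (not isolated)
Conditions: 3 (1.5 equiv), (S)-3,3'-bis(2,4,6-triisopropylphenyl)-1,1'-binaphthyl-2,2'-diyl hydrogen phosphate (10 mol %), 4 Å MS, toluene, −20 °C; aq. NaHCO3 work-up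
Reagents that add atoms: none
Why: Chiral Brønsted acid-catalysed propargylation of an aryl aldehyde, in which the allenylboronate adds through a closed six-membered SE2' transition state held in the chiral pocket of the phosphoric acid, so that one aldehyde face is selected and the C7' carbinol centre is set as (S); aqueous work-up cleaves the B–O bond of 4.

**Step 3**
Reactants: 5 (S)-1-Ar-but-3-yn-1-ol
Product: 6 (S)-5-Ar-dihydrofuran-3(2H)-one
Conditions: [2-(dicyclohexylphosphino)-3,6-dimethoxy-2',4',6'-triisopropylbiphenyl]AuNTf2 (5 mol %), 2,6-dibromopyridine N-oxide (1.5 equiv), ClCH2CH2Cl, rt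
Reagents that add atoms: 2,6-dibromopyridine N-oxide, [O-][n+]1c(Br)cccc1Br
Why: Gold-catalysed oxidative cyclisation of a homopropargylic alcohol, in which the N-oxide attacks the gold-activated terminal alkyne at its internal carbon, loss of the pyridine leaves an α-oxo gold carbene at the terminal carbon and O–H insertion by the carbinol closes the oxolan-3-one; the weakly basic 2,6-dibromopyridine needs no acid additive, so the acid-sensitive benzylic centre, which takes no part in the bond changes, should keep its configuration.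

**Step 4**
Reactants: 6 (S)-5-Ar-dihydrofuran-3(2H)-one
Product: 8 (S)-5-Ar-3-(tert-butyldimethylsilyloxy)-2,5-dihydrofuran, via lithium enolate 7 (not isolated)
Conditions: LiN(iPr)2 (1.1 equiv), THF, −78 °C; TBSOTf (1.2 equiv), −78 °C; Et3N, aq. NaHCO3
Reagents that add atoms: tert-butyldimethylsilyl trifluoromethanesulfonate, CC(C)(C)[Si](C)(C)OS(=O)(=O)C(F)(F)F
Why: Kinetic enolisation, in which the lithium amide should remove a C4 proton (the α-carbon that does not carry the ring oxygen, as in the formation of 2,5-dihydrofuran-3-yl enol derivatives from oxolan-3-one) and O-silylation of enolate 7 fixes the C3=C4 (C8=C8') double bond; C5 (C7') is not touched.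

**Step 5**
Reactants: 9 homovanillic acid
Product: 10 tert-butyldimethylsilyl 2-Ar-acetate
Conditions: TBSCl (2.3 equiv), imidazole (4 equiv), DMF, rt
Reagents that add atoms: tert-butyldimethylsilyl chloride, CC(C)(C)[Si](C)(C)Cl
Why: Imidazole-promoted silylation of both the phenol and the carboxylic acid gives the silyl ether silyl ester in one operation.

**Step 6**
Reactants: 10 tert-butyldimethylsilyl 2-Ar-acetate
Product: 11 2-Ar-acetyl chloride
Conditions: (COCl)2 (1.2 equiv), N,N-dimethylformamide (5 mol %), CH2Cl2, 0 °C → rt; evaporate, use crude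
Reagents that add atoms: oxalyl chloride, O=C(Cl)C(=O)Cl
Why: Silyl esters are converted by the Vilsmeier chloride (oxalyl chloride with catalytic DMF) directly into acid chlorides with release of TBSCl in place of HCl, so the aryl silyl ether is not exposed to acid.

**Step 7**
Reactants: 8 (S)-5-Ar-3-(tert-butyldimethylsilyloxy)-2,5-dihydrofuran; 11 2-Ar-acetyl chloride
Product: 14 (1S,4S,5R,7R)-4,7-di-Ar-1-(tert-butyldimethylsilyloxy)-3-oxabicyclo[3.2.0]heptan-6-one, via aryl ketene 12 (not isolated), via endo-aryl cyclobutanone 13 (not isolated)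
Conditions: Et3N (4 equiv), toluene, 70 °C, 11 (2.5 equiv) added over 8 h; short silica pad (toluene) to remove Et3NHCl and ketene dimer; 1,8-diazabicyclo[5.4.0]undec-7-ene (0.3 equiv), toluene, rt
Reagents that add atoms: none
Why: Et3N dehydrochlorinates 11 to ketene 12, which is kept at low concentration and adds to the electron-rich C8=C8' silyl enol ether of 8 in an asynchronous thermal [2+2] cycloaddition, the nucleophilic C8' (C4 of the dihydrofuran) bonding to the ketene carbonyl carbon C9' and the silyloxy-stabilised C8 then bonding to the aryl-bearing ketene carbon C7. The closest known reactions are the cycloadditions of ketenes generated in situ with silyl enol ethers, which give 3-silyloxycyclobutanones, and of aryl ketenes with cyclic enol ethers. The cyclobutanone closes by this intermolecular two-bond annulation (the second bond is a four-membered closure of the enolate carbon onto the silyloxocarbenium carbon), and its fusion to ring A is necessarily cis. C8 and C8' are set by the C7' stereocentre, whose aryl group shields one face of the nearly flat dihydrofuran so that the ketene adds anti to it, and the regiochemistry follows from the polarity of the enol ether. C7 is set under thermodynamic control: the expected kinetic adduct 13 (aryl endo, the usual outcome for monosubstituted ketenes) has an acidic benzylic α-hydrogen and DBU should equilibrate it through the enol to 14, in which the aryl lies on the convex face next to the small bridgehead oxygen instead of over ring A next to C9. The step needs the cycloaddition to outrun ketene dimerisation, which slow addition of excess 11 and the high nucleophilicity of a trisubstituted silyl enol ether should secure, while the bulky silyl group disfavours silyl transfer and opening of the 3-silyloxycyclobutanone.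

**Step 8**
Reactants: 14 (1S,4S,5R,7R)-4,7-di-Ar-1-(tert-butyldimethylsilyloxy)-3-oxabicyclo[3.2.0]heptan-6-one
Product: 15 (1R,4R,5S,8S)-4,8-di-Ar-5-(tert-butyldimethylsilyloxy)-3,7-dioxabicyclo[3.3.0]octan-2-one
Conditions: mCPBA (1.5 equiv), NaHCO3, CH2Cl2, 0 °C
Reagents that add atoms: 3-chloroperbenzoic acid, O=C(OO)c1cccc(Cl)c1
Why: Baeyer–Villiger oxidation of a strained cyclobutanone, in which the benzylic C7 carrying an electron-rich aryl group should migrate in the Criegee adduct in preference to the ring-fusion C8' (deactivated by two β-oxygen substituents) and does so with retention, so that oxygen enters between C9' and C7 and the (7R) configuration is kept.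

**Step 9**
Reactants: 15 (1R,4R,5S,8S)-4,8-di-Ar-5-(tert-butyldimethylsilyloxy)-3,7-dioxabicyclo[3.3.0]octan-2-one
Product: 16 (R)-Ar[(3S,4R,5S)-5-Ar-4-(hydroxymethyl)-3-(tert-butyldimethylsilyloxy)oxolan-3-yl]methanol
Conditions: LiBH4 (3 equiv), THF, 0 °C → rt; aq. NH4Cl
Reagents that add atoms: none
Why: Lithium borohydride reduces the γ-lactone to the primary C9' alcohol and the benzylic C7 alcohol without breaking a bond to any stereocentre and without cleaving the aryl or tertiary silyl ethers, which LiAlH4 might attack.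

**Step 10**
Reactants: 16 (R)-Ar[(3S,4R,5S)-5-Ar-4-(hydroxymethyl)-3-(tert-butyldimethylsilyloxy)oxolan-3-yl]methanol
Product: 18 (1S,2R,5R,6S)-2,6-di-Ar-1-(tert-butyldimethylsilyloxy)-3,7-dioxabicyclo[3.3.0]octane, via primary tosylate 17 (not isolated)
Conditions: TsCl (1.3 equiv), pyridine, 4-(dimethylamino)pyridine (10 mol %), 0 °C → rt, then 50 °C
Reagents that add atoms: none
Why: Selective sulfonylation of the unhindered primary alcohol followed by 5-exo-tet Williamson closure by the neutral benzylic hydroxyl forms ring B with the C7–O bond intact, so C7 keeps its configuration, and the absence of a free alkoxide avoids 1,2-migration of the neighbouring tertiary silyl group.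

**Step 11**
Reactants: 18 (1S,2R,5R,6S)-2,6-di-Ar-1-(tert-butyldimethylsilyloxy)-3,7-dioxabicyclo[3.3.0]octane
Product: 19 8-hydroxypinoresinol
Conditions: Bu4NF (4 equiv), AcOH (4 equiv), THF, 0 °C → 40 °C
Reagents that add atoms: none
Why: Fluoride cleaves the two aryl silyl ethers and the tertiary silyl ether, and acetic acid buffering keeps the phenols protonated so that the para-hydroxybenzylic ethers do not open through quinone methides and no stereocentre is disturbed.

**Compound list**
1 | vanillin (4-hydroxy-3-methoxybenzaldehyde) | COc1cc(C=O)ccc1O | starting material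
2 | 4-(tert-butyldimethylsilyloxy)-3-methoxybenzaldehyde | COc1cc(C=O)ccc1O[Si](C)(C)C(C)(C)C | intermediate
3 | allenylboronic acid pinacol ester (4,4,5,5-tetramethyl-2-(propa-1,2-dienyl)-1,3,2-dioxaborolane) | C=C=CB1OC(C)(C)C(C)(C)O1 | starting material
4 | (S)-2-{1-[4-(tert-butyldimethylsilyloxy)-3-methoxyphenyl]but-3-ynyloxy}-4,4,5,5-tetramethyl-1,3,2-dioxaborolane | COc1cc([C@@H](OB2OC(C)(C)C(C)(C)O2)CC#C)ccc1O[Si](C)(C)C(C)(C)C | intermediate
5 | (S)-1-[4-(tert-butyldimethylsilyloxy)-3-methoxyphenyl]but-3-yn-1-ol | COc1cc([C@@H](O)CC#C)ccc1O[Si](C)(C)C(C)(C)C | intermediate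
6 | (S)-5-[4-(tert-butyldimethylsilyloxy)-3-methoxyphenyl]dihydrofuran-3(2H)-one | COc1cc([C@H]2OCC(=O)C2)ccc1O[Si](C)(C)C(C)(C)C | intermediate
7 | lithium (S)-5-[4-(tert-butyldimethylsilyloxy)-3-methoxyphenyl]-2,5-dihydrofuran-3-olate | COc1cc([C@H]2OCC([O-])=C2)ccc1O[Si](C)(C)C(C)(C)C.[Li+] | intermediate
8 | (S)-5-[4-(tert-butyldimethylsilyloxy)-3-methoxyphenyl]-3-(tert-butyldimethylsilyloxy)-2,5-dihydrofuran | COc1cc([C@H]2OCC(O[Si](C)(C)C(C)(C)C)=C2)ccc1O[Si](C)(C)C(C)(C)C | intermediate
9 | homovanillic acid (4-hydroxy-3-methoxyphenylacetic acid) | COc1cc(CC(=O)O)ccc1O | starting material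
10 | tert-butyldimethylsilyl 2-[4-(tert-butyldimethylsilyloxy)-3-methoxyphenyl]acetate | COc1cc(CC(=O)O[Si](C)(C)C(C)(C)C)ccc1O[Si](C)(C)C(C)(C)C | intermediate
11 | 2-[4-(tert-butyldimethylsilyloxy)-3-methoxyphenyl]acetyl chloride | COc1cc(CC(=O)Cl)ccc1O[Si](C)(C)C(C)(C)C | intermediate
12 | [4-(tert-butyldimethylsilyloxy)-3-methoxyphenyl]ketene | O=C=Cc1ccc(O[Si](C)(C)C(C)(C)C)c(OC)c1 | intermediate
13 | (1S,4S,5R,7S)-1-(tert-butyldimethylsilyloxy)-4,7-bis[4-(tert-butyldimethylsilyloxy)-3-methoxyphenyl]-3-oxabicyclo[3.2.0]heptan-6-one (7-aryl endo) | COc1cc([C@H]2OC[C@]3(O[Si](C)(C)C(C)(C)C)[C@H](c4ccc(O[Si](C)(C)C(C)(C)C)c(OC)c4)C(=O)[C@H]23)ccc1O[Si](C)(C)C(C)(C)C | intermediate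
14 | (1S,4S,5R,7R)-1-(tert-butyldimethylsilyloxy)-4,7-bis[4-(tert-butyldimethylsilyloxy)-3-methoxyphenyl]-3-oxabicyclo[3.2.0]heptan-6-one (7-aryl exo, cis to the silyloxy group) | COc1cc([C@H]2OC[C@]3(O[Si](C)(C)C(C)(C)C)[C@@H](c4ccc(O[Si](C)(C)C(C)(C)C)c(OC)c4)C(=O)[C@H]23)ccc1O[Si](C)(C)C(C)(C)C | intermediate
15 | (1R,4R,5S,8S)-5-(tert-butyldimethylsilyloxy)-4,8-bis[4-(tert-butyldimethylsilyloxy)-3-methoxyphenyl]-3,7-dioxabicyclo[3.3.0]octan-2-one | COc1cc([C@H]2OC[C@]3(O[Si](C)(C)C(C)(C)C)[C@@H](c4ccc(O[Si](C)(C)C(C)(C)C)c(OC)c4)OC(=O)[C@H]23)ccc1O[Si](C)(C)C(C)(C)C | intermediate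
16 | (R)-[4-(tert-butyldimethylsilyloxy)-3-methoxyphenyl]{(3S,4R,5S)-3-(tert-butyldimethylsilyloxy)-5-[4-(tert-butyldimethylsilyloxy)-3-methoxyphenyl]-4-(hydroxymethyl)oxolan-3-yl}methanol | COc1cc([C@H]2OC[C@](O[Si](C)(C)C(C)(C)C)([C@H](O)c3ccc(O[Si](C)(C)C(C)(C)C)c(OC)c3)[C@@H]2CO)ccc1O[Si](C)(C)C(C)(C)C | intermediate
17 | primary 4-methylbenzenesulfonate of 16 (at the C9' hydroxymethyl group) | COc1cc([C@H]2OC[C@](O[Si](C)(C)C(C)(C)C)([C@H](O)c3ccc(O[Si](C)(C)C(C)(C)C)c(OC)c3)[C@@H]2COS(=O)(=O)c4ccc(C)cc4)ccc1O[Si](C)(C)C(C)(C)C | intermediate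
18 | (1S,2R,5R,6S)-1-(tert-butyldimethylsilyloxy)-2,6-bis[4-(tert-butyldimethylsilyloxy)-3-methoxyphenyl]-3,7-dioxabicyclo[3.3.0]octane | COc1cc([C@H]2OC[C@]3(O[Si](C)(C)C(C)(C)C)[C@@H](c4ccc(O[Si](C)(C)C(C)(C)C)c(OC)c4)OC[C@H]23)ccc1O[Si](C)(C)C(C)(C)C | intermediate
19 | 8-hydroxypinoresinol, (1S,2R,5R,6S)-2,6-bis(4-hydroxy-3-methoxyphenyl)-3,7-dioxabicyclo[3.3.0]octan-1-ol | COc1cc([C@H]2OC[C@]3(O)[C@@H](c4ccc(O)c(OC)c4)OC[C@H]23)ccc1O | target

**Step count**
Total: 11 steps. Longest linear sequence: 9 steps (steps 1–4 and 7–11, from vanillin).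

**Steps most likely to fail**

1. Step 7. The ketene may dimerise faster than it adds to the hindered trisubstituted enol ether, or the zwitterion may collapse by silyl transfer or ring opening instead of closing the four-membered ring. The fallback sets out from 10 and 8 and comes back at 14. Ester 10 would be α-chlorinated through its lithium enolate (LiN(SiMe3)2, THF, −78 °C; N-chlorosuccinimide) to tert-butyldimethylsilyl 2-chloro-2-Ar-acetate F1. Oxalyl chloride with catalytic DMF would turn this into 2-chloro-2-Ar-acetyl chloride F2. With Et3N, F2 gives the aryl(chloro)ketene F3, a much stronger electrophile that dimerises more slowly. Its [2+2] addition to 8, with the same regiochemistry and facial sense, would give the 7-chloro cyclobutanone F4. Radical dechlorination (Bu3SnH, azobisisobutyronitrile, toluene, 80 °C) followed by the same DBU equilibration of C7 would deliver 14.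

2. Step 4. Deprotonation may occur in part on the oxygen-flanked C2 side, which places the enol ether double bond at C2=C3. The fallback makes the enolate regiospecifically; it sets out from 2 and comes back at 7. Corey–Fuchs olefination (CBr4, PPh3, CH2Cl2) would give the dibromoalkene F5. BuLi (2 equiv) and then 2-(tert-butyldimethylsilyloxy)-N-methoxy-N-methylacetamide would give the ynone F6. Camphorsulfonic acid in MeOH would free the primary alcohol while the aryl silyl ether survives, and 5-endo-dig closure onto the ynone (catalytic AgOTf) would give the achiral 5-Ar-furan-3(2H)-one F7. Copper hydride conjugate reduction (Cu(OAc)2, DTBM-SEGPHOS in the enantiomer that gives (S), diethoxymethylsilane, toluene) places hydride on C5 and leaves the diethoxymethylsilyl enol ether F8 with the double bond fixed at C3=C4. MeLi at −78 °C cleaves F8 to lithium enolate 7, which TBSOTf silylates to 8.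

3. Step 8. The ring-fusion carbon C8' may migrate in competition with benzylic C7, giving the wrong lactone, or the peracid may attack the electron-rich arenes. The fallback sets out from 14 and comes back at 18. Irradiation of 14 in MeOH (Pyrex-filtered medium-pressure mercury lamp) would cleave the benzylic C7–C9' bond of the excited ketone, and the resulting acyl–benzyl biradical recloses through oxygen to an oxacarbene that inserts into MeOH. The product is the methyl acetal F9, with oxygen already between C7 and C9'. Et3SiH with BF3·OEt2 in CH2Cl2 at −78 °C would reduce the acetal carbon to CH2 and give 18, bypassing steps 9 and 10.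

**Further compounds**
F1 | step 7 | tert-butyldimethylsilyl 2-chloro-2-[4-(tert-butyldimethylsilyloxy)-3-methoxyphenyl]acetate | COc1cc(C(Cl)C(=O)O[Si](C)(C)C(C)(C)C)ccc1O[Si](C)(C)C(C)(C)C
F2 | step 7 | 2-chloro-2-[4-(tert-butyldimethylsilyloxy)-3-methoxyphenyl]acetyl chloride | COc1cc(C(Cl)C(Cl)=O)ccc1O[Si](C)(C)C(C)(C)C
F3 | step 7 | [4-(tert-butyldimethylsilyloxy)-3-methoxyphenyl](chloro)ketene | O=C=C(Cl)c1ccc(O[Si](C)(C)C(C)(C)C)c(OC)c1
F4 | step 7 | (1S,4S,5R)-7-chloro-1-(tert-butyldimethylsilyloxy)-4,7-bis[4-(tert-butyldimethylsilyloxy)-3-methoxyphenyl]-3-oxabicyclo[3.2.0]heptan-6-one (C7 epimers) | COc1cc([C@H]2OC[C@]3(O[Si](C)(C)C(C)(C)C)C(Cl)(c4ccc(O[Si](C)(C)C(C)(C)C)c(OC)c4)C(=O)[C@H]23)ccc1O[Si](C)(C)C(C)(C)C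
F5 | step 4 | tert-butyl[4-(2,2-dibromovinyl)-2-methoxyphenoxy]dimethylsilane | COc1cc(C=C(Br)Br)ccc1O[Si](C)(C)C(C)(C)C
F6 | step 4 | 1-(tert-butyldimethylsilyloxy)-4-[4-(tert-butyldimethylsilyloxy)-3-methoxyphenyl]but-3-yn-2-one | COc1cc(C#CC(=O)CO[Si](C)(C)C(C)(C)C)ccc1O[Si](C)(C)C(C)(C)C
F7 | step 4 | 5-[4-(tert-butyldimethylsilyloxy)-3-methoxyphenyl]furan-3(2H)-one | COc1cc(C2=CC(=O)CO2)ccc1O[Si](C)(C)C(C)(C)C
F8 | step 4 | (S)-5-[4-(tert-butyldimethylsilyloxy)-3-methoxyphenyl]-3-[diethoxy(methyl)silyloxy]-2,5-dihydrofuran | COc1cc([C@H]2OCC(O[Si](C)(OCC)OCC)=C2)ccc1O[Si](C)(C)C(C)(C)C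
F9 | step 8 | (1S,2R,5R,6S)-1-(tert-butyldimethylsilyloxy)-2,6-bis[4-(tert-butyldimethylsilyloxy)-3-methoxyphenyl]-4-methoxy-3,7-dioxabicyclo[3.3.0]octane (acetal epimers) | COc1cc([C@H]2OC[C@]3(O[Si](C)(C)C(C)(C)C)[C@@H](c4ccc(O[Si](C)(C)C(C)(C)C)c(OC)c4)OC(OC)[C@H]23)ccc1O[Si](C)(C)C(C)(C)C
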